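**Retrosynthetic overview**
1. The last C–C bond is C2–C3. SmI2 turns one formyl carbon of a C2/C3 dialdehyde into a nucleophilic ketyl (a hydroxy-carbanion equivalent) that attacks the other formyl carbon. This closes the ten-membered ring and sets both carbinol centres at once. The C3 butyrate and C2 acetate follow.
2. γ-Lactone: C17–C19 come from L-lactic acid. Its Seebach dioxolanone enolate adds to C8 of an 8,9-diketone, O7 closes the lactone, and the C9 ketone is then reduced under Felkin–Anh control.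
3. C8 is a 1,3-dithiane linchpin that is acylated twice. One acyl partner is 4-methyl-5,6-dihydropyran-2-one (C3–C7, with the 5Z alkene inherited from the ring). The other is a bicyclic lactone that carries the cyclohexane (C9).
4. Cyclohexane: a catalytic asymmetric Diels–Alder reaction sets C1, C10 and C11. A temporary trans-fused lactone locks the conformation for α-face borylation/oxidation at C14 and hydroxyl-directed reduction at C12.
5. Ring order: cyclohexane, temporary C2–O–C9 lactone (opened again), γ-lactone, ten-membered ring.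

Convention and assumption (one line): briarane numbering is used (C1 quaternary with Me-15, C5 with Me-16, C11 with Me-20, C17 with Me-18, C19 lactone C=O; β = the face of Me-15); the target is 1R,2R,3S,5Z,7S,8R,9S,10S,11R,12S,14S,17R; ethyl (E)-3-methyl-4-oxobut-2-enoate and 4-methyl-5,6-dihydro-2H-pyran-2-one are taken as catalogue chemicals.

**Step 1**
Reactants: 1 pent-1-en-3-one
Product: 2 (Z)-3-(tert-butyldimethylsilyloxy)penta-1,3-diene
Conditions: TBSOTf, Et3N, Et2O, 0 °C
Reagents that add atoms: tert-butyldimethylsilyl triflate, CC(C)(C)[Si](C)(C)OS(=O)(=O)C(F)(F)F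
Why: Soft enolisation (silyl enol ether formation) at the only enolisable side gives the Z dienol ether, in which the methyl group points away from the vinyl group.

**Step 2**
Reactants: 2 (Z)-3-(tert-butyldimethylsilyloxy)penta-1,3-diene; 3 ethyl (E)-3-methyl-4-oxobut-2-enoate
Product: 4 ethyl (1S,2R,6S)-3-(tert-butyldimethylsilyloxy)-6-formyl-2,6-dimethylcyclohex-3-ene-1-carboxylate (C10 S, C11 R, C1 S)
Conditions: oxazaborolidine from (R)-α,α-diphenylprolinol and o-tolylboronic acid (10 mol %), Tf2NH (10 mol %), CH2Cl2, −78 to −40 °C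
Reagents that add atoms: none
Why: In this catalytic enantioselective Diels–Alder reaction the cationic boron binds the formyl group so that the silyloxy-activated terminus C11 bonds to C10 and C14 to C1, the α-methyl group keeps the formyl exo and the ester endo (Me-20 cis to C9), the E dienophile fixes C2 and C9 trans, and the shielded catalyst face sets the absolute configuration of C1, C10 and C11.

**Step 3**
Reactants: 4 Diels–Alder adduct
Product: 6 (3aS,7R,7aS)-6-(tert-butyldimethylsilyloxy)-3a,7-dimethyl-3a,4,7,7a-tetrahydro-2-benzofuran-1(3H)-one, via hydroxy ester 5 (not isolated)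
Conditions: NaBH4, EtOH, −10 °C to rt
Reagents that add atoms: none
Why: Chemoselective borohydride reduction of the aldehyde and alkoxide lactonisation onto the trans-vicinal ester give the trans-fused γ-lactone, which changes no stereocentre and locks the chair in which Me-15 is axial.

**Step 4**
Reactants: 6 lactone silyl enol ether
Product: 7 (3aS,7R,7aS)-3a,7-dimethyl-3,3a,7,7a-tetrahydro-2-benzofuran-1,6-dione (C13=C14 enone)
Conditions: Pd(OAc)2 (10 mol %), O2 (1 atm), DMSO, 40 °C
Reagents that add atoms: none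
Why: In the Saegusa–Ito oxidation, palladation at C13 and β-hydride loss from C14 give the enone regiospecifically under neutral conditions that leave the epimerisable C11 untouched.

**Step 5**
Reactants: 7 enone lactone
Product: 9 (3aS,4S,7R,7aS)-4-hydroxy-3a,7-dimethylhexahydro-2-benzofuran-1,6-dione (14α-OH), via 14α-boronate 8 (not isolated)
Conditions: CuCl (5 mol %), Xantphos (5 mol %), NaOt-Bu (10 mol %), B2pin2, MeOH, THF, rt; then H2O2, pH 7 buffer, 0 °C
Reagents that add atoms: hydrogen peroxide, OO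
Why: In this copper-catalysed conjugate borylation with stereoretentive C–B oxidation the boryl copper adds axially to C14 anti to the axial Me-15, the same sense as cuprate or peroxide attack at C1 of 5α-steroid 1-en-3-ones, which sets 14α-O.

**Step 6**
Reactants: 9 β-hydroxy ketone
Product: 10 (3aS,4S,6S,7R,7aS)-4,6-dihydroxy-3a,7-dimethylhexahydro-2-benzofuran-1(3H)-one (12β,14α-diol)
Conditions: Me4NBH(OAc)3, MeCN/AcOH, −25 °C
Reagents that add atoms: none
Why: In the Evans–Saksena hydroxyl-directed reduction the borohydride bound to the 14α-oxygen delivers hydride to the α face of C12 and gives the 1,3-anti diol (12β-OH).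

**Step 7**
Reactants: 10 diol lactone
Product: 11 (3aS,4S,6S,7R,7aS)-3a,7-dimethyl-4,6-bis(triethylsilyloxy)hexahydro-2-benzofuran-1(3H)-one
Conditions: TESOTf, 2,6-lutidine, CH2Cl2, −40 to 0 °C
Reagents that add atoms: triethylsilyl triflate, CC[Si](CC)(CC)OS(=O)(=O)C(F)(F)F
Why: Silyl ether protection with the reactive triflate covers both the equatorial and the hindered axial hydroxyl without touching any stereocentre.

**Step 8**
Reactants: 12 1,3-dithiane; 13 4-methyl-5,6-dihydro-2H-pyran-2-one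
Product: 15 (Z)-1-(1,3-dithian-2-yl)-5-hydroxy-3-methylpent-2-en-1-one (in equilibrium with its hemiketal), via 2-lithio-1,3-dithiane 14 (not isolated)
Conditions: n-BuLi, THF, −25 °C; then 13 (0.45 equiv), −78 °C; H2O
Reagents that add atoms: none
Why: In this Corey–Seebach acyl anion acylation the lithiodithiane adds 1,2 because C5 is fully substituted, a second equivalent deprotonates the acidic 2-acyldithiane and so stops over-addition, and the ring origin of the alkene fixes the 5Z geometry.

**Step 9**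
Reactants: 15 hydroxy enone
Product: 16 (Z)-5-(tert-butyldiphenylsilyloxy)-1-(1,3-dithian-2-yl)-3-methylpent-2-en-1-one
Conditions: TBDPSCl, imidazole, DMF, 0 °C
Reagents that add atoms: tert-butyldiphenylsilyl chloride, CC(C)(C)[Si](Cl)(c1ccccc1)c1ccccc1
Why: Silylation of the primary alcohol traps the open-chain form and installs a group that survives organolithiums and buffered fluoride.

**Step 10**
Reactants: 16 dithianyl enone
Product: 17 (S,Z)-5-(tert-butyldiphenylsilyloxy)-1-(1,3-dithian-2-yl)-3-methylpent-2-en-1-ol (7S)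
Conditions: Me-CBS oxazaborolidine (20 mol %, enantiomer chosen for 17), catecholborane, toluene, −78 °C
Reagents that add atoms: none
Why: In the Corey–Bakshi–Shibata reduction the dithianyl group acts as the large substituent, the choice of catalyst enantiomer gives the 7S allylic alcohol, and catecholborane at low temperature spares the alkene.

**Step 11**
Reactants: 17 (7S)-dithianyl carbinol; 11 bis-TES lactone
Product: 19 C9 ketone with C8 dithiane (7S-OH, C3-OTBDPS chain; cyclohexane with 1β-Me, 1α-CH2OH, 10α-H, 11β-Me, 12β,14α-bis-OTES), via dilithio species 18 (not isolated)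
Conditions: t-BuLi (2.1 equiv), THF/HMPA, −78 °C; then 11, −78 to −50 °C; AcOH, −78 °C
Reagents that add atoms: none
Why: In this Corey–Seebach acylation the alkoxide next to the carbanion prevents β-elimination, the strained trans-fused lactone is opened to form C8–C9, and the tetrahedral adduct lasts until the cold acid quench, so neither over-addition nor retro-aldol at C7 occurs and no stereocentre is formed or lost.

**Step 12**
Reactants: 19 keto diol
Product: 21 C2-OTBDPS C7-OTES keto dithiane, via C2 mono-silyl ether 20 (not isolated)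
Conditions: TBDPSCl, imidazole, CH2Cl2, 0 °C; then TESOTf, 2,6-lutidine, −20 °C
Reagents that add atoms: tert-butyldiphenylsilyl chloride, CC(C)(C)[Si](Cl)(c1ccccc1)c1ccccc1; triethylsilyl triflate, CC[Si](CC)(CC)OS(=O)(=O)C(F)(F)F
Why: Sequential silyl ether formation uses sterics, because the bulky chloride takes only the primary C2 hydroxyl and the triflate then covers the hindered allylic C7 hydroxyl with a bulky, non-chelating and fluoride-labile group.

**Step 13**
Reactants: 21 keto dithiane
Product: 22 8,9-diketone (7S-OTES)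
Conditions: Hg(ClO4)2, CaCO3, THF/H2O, 0 °C
Reagents that add atoms: water, O
Why: Thiophilic hydrolysis of the dithioketal by divalent mercury under carbonate buffering unmasks C8 within minutes without affecting the alkene, the silyl ethers or C10.

**Step 14**
Reactants: 23 (S)-lactic acid; 24 pivalaldehyde
Product: 25 (2S,5S)-2-tert-butyl-5-methyl-1,3-dioxolan-4-one
Conditions: TsOH (cat.), pentane, reflux (Dean–Stark); recrystallisation
Reagents that add atoms: none
Why: Seebach acetalisation (self-regeneration of stereocentres) gives mainly the cis acetal, whose new acetal centre stores the chirality of the lactate.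

**Step 15**
Reactants: 25 lactate dioxolanone; 22 8,9-diketone
Product: 27 C8 tertiary carbinol (8S) bearing the (2S,5R-type) dioxolanone at C17 (17R), with the C9 ketone retained, via lithium enolate 26 (not isolated)
Conditions: LDA, THF, −78 °C; then 22, −78 °C; AcOH
Reagents that add atoms: none
Why: In the Seebach aldol addition the enolate reacts anti to the tert-butyl group (net retention, 17R) at the less hindered and more electrophilic C8 carbonyl, on the polar Felkin–Anh face where the C7 silyloxy group is anti to the nucleophile, which sets 8S.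

**Step 16**
Reactants: 27 aldol adduct
Product: 29 γ-lactone (7S,8S,17R; 8-OH and 17-OH free, C9 ketone, 12β-OH and 14α-OH free, C2 and C3 as TBDPS ethers), via desilylated dioxolanone 28 (not isolated)
Conditions: HF·pyridine, pyridine, THF, 0 °C; then DBU (10 mol %), CH2Cl2, 0 °C
Reagents that add atoms: none
Why: Buffered fluoride removes only the three TES groups, and the freed C7 hydroxyl then opens the activated dioxolanone carbonyl (transacylative lactonisation with loss of pivalaldehyde), so that 8-OH and 17-OH end up trans with no stereocentre touched.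

**Step 17**
Reactants: 29 keto lactone
Product: 31 9,12,14-triacetate (9S), via 9S-carbinol 30 (not isolated)
Conditions: NaBH4, CeCl3·7H2O, MeOH, −78 °C; evaporation; then Ac2O, pyridine, DMAP (cat.), 0 °C to rt
Reagents that add atoms: acetic anhydride, CC(=O)OC(C)=O
Why: The Luche reduction follows matched Felkin–Anh models (hydride anti to C1 at C10 and anti to O8 at C8) and sets 9S, and immediate acetylation of the three secondary alcohols forestalls migration of the lactone to O9 while the tertiary alcohols stay free.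

**Step 18**
Reactants: 31 triacetate bis-TBDPS ether
Product: 32 C2,C3 primary diol
Conditions: HF·pyridine (excess), THF, rt
Reagents that add atoms: none
Why: Acidic fluoride desilylation frees both primary alcohols without the acetyl migration that basic fluoride would cause.

**Step 19**
Reactants: 32 diol
Product: 33 C2,C3 dialdehyde
Conditions: Dess–Martin periodinane, NaHCO3, CH2Cl2, 0 °C
Reagents that add atoms: none
Why: Buffered Dess–Martin oxidation converts both primary alcohols in one operation and does not move the β,γ-alkene of the C3 aldehyde into conjugation.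

**Step 20**
Reactants: 33 dialdehyde
Product: 34 ten-membered 2R,3S-diol
Conditions: SmI2 (4 equiv), t-BuOH, THF (0.001 M, slow addition), −20 °C to rt; H2O
Reagents that add atoms: none
Why: In this samarium diiodide pinacol macrocyclisation single-electron reduction makes one formyl carbon a nucleophilic ketyl that attacks the other formyl carbon, both oxygens stay bridged on trivalent samarium so that the cis (erythro) diol forms, and the quaternary C1 (ketyl oxygen turned away from axial Me-15 and the 14-acetate) together with the tether stiffened by the Z alkene and the lactone exposes the faces that give 2R,3S.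

**Step 21**
Reactants: 34 macrocyclic diol
Product: 36 CNP0251217.1 (target), via C3 monobutyrate 35 (not isolated)
Conditions: (PrCO)2O (1.1 equiv), Et3N, DMAP (cat.), CH2Cl2, −30 °C; then Ac2O, DMAP, rt
Reagents that add atoms: butyric anhydride, CCCC(=O)OC(=O)CCC; acetic anhydride, CC(=O)OC(C)=O
Why: Sterically differentiated DMAP-catalysed acylation puts the butyrate on the open C3 hydroxyl first, the neopentyl C2 hydroxyl is then acetylated, and the tertiary 8-OH and 17-OH do not react.

**Compound list**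
1 | pent-1-en-3-one | CCC(=O)C=C | starting material
2 | (Z)-3-(tert-butyldimethylsilyloxy)penta-1,3-diene | C=C/C(O[Si](C)(C)C(C)(C)C)=C/C | intermediate
3 | ethyl (E)-3-methyl-4-oxobut-2-enoate | CCOC(=O)/C=C(\C)C=O | starting material
4 | ethyl (1S,2R,6S)-3-(TBSO)-6-formyl-2,6-dimethylcyclohex-3-ene-1-carboxylate | CCOC(=O)[C@H]1[C@@H](C)C(O[Si](C)(C)C(C)(C)C)=CC[C@]1(C)C=O | intermediate
5 | ethyl (1S,2R,6S)-3-(TBSO)-6-(hydroxymethyl)-2,6-dimethylcyclohex-3-ene-1-carboxylate | CCOC(=O)[C@H]1[C@@H](C)C(O[Si](C)(C)C(C)(C)C)=CC[C@]1(C)CO | intermediate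
6 | trans-fused lactone silyl enol ether (3aS,7R,7aS) | O=C1OC[C@@]2(C)CC=C(O[Si](C)(C)C(C)(C)C)[C@H](C)[C@H]12 | intermediate
7 | trans-fused lactone enone (3aS,7R,7aS) | O=C1OC[C@@]2(C)C=CC(=O)[C@H](C)[C@H]12 | intermediate
8 | 14α-(pinacolatoboryl) keto lactone | O=C1OC[C@@]2(C)[C@@H](B3OC(C)(C)C(C)(C)O3)CC(=O)[C@H](C)[C@H]12 | intermediate
9 | 14α-hydroxy keto lactone (3aS,4S,7R,7aS) | O=C1OC[C@@]2(C)[C@@H](O)CC(=O)[C@H](C)[C@H]12 | intermediate
10 | 12β,14α-dihydroxy lactone (3aS,4S,6S,7R,7aS) | O=C1OC[C@@]2(C)[C@@H](O)C[C@H](O)[C@H](C)[C@H]12 | intermediate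
11 | 12β,14α-bis(triethylsilyloxy) lactone | O=C1OC[C@@]2(C)[C@@H](O[Si](CC)(CC)CC)C[C@H](O[Si](CC)(CC)CC)[C@H](C)[C@H]12 | intermediate
12 | 1,3-dithiane | C1CSCSC1 | starting material
13 | 4-methyl-5,6-dihydro-2H-pyran-2-one | CC1=CC(=O)OCC1 | starting material
14 | 2-lithio-1,3-dithiane | [Li]C1SCCCS1 | intermediate
15 | (Z)-1-(1,3-dithian-2-yl)-5-hydroxy-3-methylpent-2-en-1-one | OCC/C(C)=C\C(=O)C1SCCCS1 | intermediate
16 | (Z)-5-(TBDPSO)-1-(1,3-dithian-2-yl)-3-methylpent-2-en-1-one | CC(C)(C)[Si](c1ccccc1)(c1ccccc1)OCC/C(C)=C\C(=O)C1SCCCS1 | intermediate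
17 | (S,Z)-5-(TBDPSO)-1-(1,3-dithian-2-yl)-3-methylpent-2-en-1-ol | CC(C)(C)[Si](c1ccccc1)(c1ccccc1)OCC/C(C)=C\[C@H](O)C1SCCCS1 | intermediate
18 | O,C-dilithio derivative of 17 | CC(C)(C)[Si](c1ccccc1)(c1ccccc1)OCC/C(C)=C\[C@H](O[Li])C1([Li])SCCCS1 | intermediate
19 | C9 ketone, C8 dithiane, 7S-OH, C2-OH | CC(C)(C)[Si](c1ccccc1)(c1ccccc1)OCC/C(C)=C\[C@H](O)C1(SCCCS1)C(=O)[C@H]1[C@@H](C)[C@@H](O[Si](CC)(CC)CC)C[C@H](O[Si](CC)(CC)CC)[C@]1(C)CO | intermediate
20 | C2-OTBDPS ether of 19 | CC(C)(C)[Si](c1ccccc1)(c1ccccc1)OCC/C(C)=C\[C@H](O)C1(SCCCS1)C(=O)[C@H]1[C@@H](C)[C@@H](O[Si](CC)(CC)CC)C[C@H](O[Si](CC)(CC)CC)[C@]1(C)CO[Si](c1ccccc1)(c1ccccc1)C(C)(C)C | intermediate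
21 | C2-OTBDPS, C7-OTES keto dithiane | CC(C)(C)[Si](c1ccccc1)(c1ccccc1)OCC/C(C)=C\[C@H](O[Si](CC)(CC)CC)C1(SCCCS1)C(=O)[C@H]1[C@@H](C)[C@@H](O[Si](CC)(CC)CC)C[C@H](O[Si](CC)(CC)CC)[C@]1(C)CO[Si](c1ccccc1)(c1ccccc1)C(C)(C)C | intermediate
22 | 8,9-diketone | CC(C)(C)[Si](c1ccccc1)(c1ccccc1)OCC/C(C)=C\[C@H](O[Si](CC)(CC)CC)C(=O)C(=O)[C@H]1[C@@H](C)[C@@H](O[Si](CC)(CC)CC)C[C@H](O[Si](CC)(CC)CC)[C@]1(C)CO[Si](c1ccccc1)(c1ccccc1)C(C)(C)C | intermediate
23 | (S)-lactic acid | C[C@H](O)C(=O)O | starting material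
24 | pivalaldehyde | CC(C)(C)C=O | starting material
25 | (2S,5S)-2-tert-butyl-5-methyl-1,3-dioxolan-4-one | C[C@@H]1O[C@H](C(C)(C)C)OC1=O | intermediate
26 | lithium enolate of 25 | CC1=C(O[Li])O[C@@H](C(C)(C)C)O1 | intermediate
27 | aldol adduct (8S,17R), C9 ketone | CC(C)(C)[Si](c1ccccc1)(c1ccccc1)OCC/C(C)=C\[C@H](O[Si](CC)(CC)CC)[C@](O)([C@@]1(C)O[C@H](C(C)(C)C)OC1=O)C(=O)[C@H]1[C@@H](C)[C@@H](O[Si](CC)(CC)CC)C[C@H](O[Si](CC)(CC)CC)[C@]1(C)CO[Si](c1ccccc1)(c1ccccc1)C(C)(C)C | intermediate
28 | adduct with the 7-, 12- and 14-hydroxyls free | CC(C)(C)[Si](c1ccccc1)(c1ccccc1)OCC/C(C)=C\[C@H](O)[C@](O)([C@@]1(C)O[C@H](C(C)(C)C)OC1=O)C(=O)[C@H]1[C@@H](C)[C@@H](O)C[C@H](O)[C@]1(C)CO[Si](c1ccccc1)(c1ccccc1)C(C)(C)C | intermediate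
29 | γ-lactone, C9 ketone | CC(C)(C)[Si](c1ccccc1)(c1ccccc1)OCC/C(C)=C\[C@@H]1OC(=O)[C@](C)(O)[C@]1(O)C(=O)[C@H]1[C@@H](C)[C@@H](O)C[C@H](O)[C@]1(C)CO[Si](c1ccccc1)(c1ccccc1)C(C)(C)C | intermediate
30 | γ-lactone, 9S-carbinol | CC(C)(C)[Si](c1ccccc1)(c1ccccc1)OCC/C(C)=C\[C@@H]1OC(=O)[C@](C)(O)[C@]1(O)[C@@H](O)[C@H]1[C@@H](C)[C@@H](O)C[C@H](O)[C@]1(C)CO[Si](c1ccccc1)(c1ccccc1)C(C)(C)C | intermediate
31 | 9,12,14-triacetate, bis-TBDPS ether | CC(C)(C)[Si](c1ccccc1)(c1ccccc1)OCC/C(C)=C\[C@@H]1OC(=O)[C@](C)(O)[C@]1(O)[C@@H](OC(C)=O)[C@H]1[C@@H](C)[C@@H](OC(C)=O)C[C@H](OC(C)=O)[C@]1(C)CO[Si](c1ccccc1)(c1ccccc1)C(C)(C)C | intermediate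
32 | seco C2,C3-diol | OCC/C(C)=C\[C@@H]1OC(=O)[C@](C)(O)[C@]1(O)[C@@H](OC(C)=O)[C@H]1[C@@H](C)[C@@H](OC(C)=O)C[C@H](OC(C)=O)[C@]1(C)CO | intermediate
33 | seco C2,C3-dialdehyde | O=CC/C(C)=C\[C@@H]1OC(=O)[C@](C)(O)[C@]1(O)[C@@H](OC(C)=O)[C@H]1[C@@H](C)[C@@H](OC(C)=O)C[C@H](OC(C)=O)[C@]1(C)C=O | intermediate
34 | macrocyclic 2R,3S-diol | O[C@H]1C/C(C)=C\[C@@H]2OC(=O)[C@](C)(O)[C@]2(O)[C@@H](OC(C)=O)[C@H]2[C@@H](C)[C@@H](OC(C)=O)C[C@H](OC(C)=O)[C@]2(C)[C@H]1O | intermediate
35 | C3 monobutyrate | CCCC(=O)O[C@H]1C/C(C)=C\[C@@H]2OC(=O)[C@](C)(O)[C@]2(O)[C@@H](OC(C)=O)[C@H]2[C@@H](C)[C@@H](OC(C)=O)C[C@H](OC(C)=O)[C@]2(C)[C@H]1O | intermediate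
36 | CNP0251217.1 | CCCC(=O)O[C@H]1C/C(C)=C\[C@@H]2OC(=O)[C@](C)(O)[C@]2(O)[C@@H](OC(C)=O)[C@H]2[C@@H](C)[C@@H](OC(C)=O)C[C@H](OC(C)=O)[C@]2(C)[C@H]1OC(C)=O | target

**Step count and risks**
Total step count: 21.
Longest linear sequence: 17 (steps 1–7, 11–13, 15–21).

The three steps most likely to fail are 20, 11 and 2.

**Step 20 (ring closure and the 2R,3S outcome).**
- The fallback sets out from 33 and comes back at 34.
- Under high dilution a triazolium-derived carbene with DBU converts the unhindered C3 aldehyde into its Breslow intermediate, which is a true acyl anion.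
- That carbon attacks the neopentyl C2 aldehyde and gives the macrocyclic 2-hydroxy-3-ketone F10.
- C3 is then set in a separate chelation-controlled reduction with Zn(BH4)2, which gives the erythro diol 34.
- Ring closure and the C3 configuration are therefore handled in two separate operations.

**Step 11 (hindered carbanion on a hindered lactone).**
- The fallback sets out from 11 and 18 and comes back at 21.
- DIBAL-H reduces 11 to the lactol F6, whose open hydroxy aldehyde form is a much smaller and more reactive electrophile.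
- After deprotonation of the lactol, 18 adds to give the C9 carbinol triol F7 as a mixture of C9 epimers. The C9 configuration does not matter at this stage.
- Silylation as in step 12 gives the C2 TBDPS ether F8 and then the C7 TES ether F9. Only the most hindered C9 hydroxyl stays free.
- Parikh–Doering oxidation (SO3·pyridine, DMSO, Et3N) then gives 21.

**Step 2 (formyl exo versus endo).**
- The fallback sets out from 2 and 3 and comes back at 7.
- If the formyl group goes endo, the cycloaddition gives the C11-epimeric adduct F1.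
- F1 is carried through the conditions of steps 3 and 4, by way of the hydroxy ester F2 and the lactone silyl enol ether F3, to the 11-epi enone F4.
- LDA at −78 °C removes H-11 and forms the cross-conjugated lithium dienolate F5.
- 2,6-Di-tert-butylphenol protonates F5 from the α face, opposite the axial Me-15, and gives 7.
- C11 is then set by kinetic protonation and not by the topology of the cycloaddition.

**Further compounds**
F1 | step 2 | C11-epimeric (formyl-endo) Diels–Alder adduct | CCOC(=O)[C@H]1[C@H](C)C(O[Si](C)(C)C(C)(C)C)=CC[C@]1(C)C=O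
F2 | step 2 | C11-epimeric hydroxy ester | CCOC(=O)[C@H]1[C@H](C)C(O[Si](C)(C)C(C)(C)C)=CC[C@]1(C)CO
F3 | step 2 | C11-epimeric lactone silyl enol ether | O=C1OC[C@@]2(C)CC=C(O[Si](C)(C)C(C)(C)C)[C@@H](C)[C@H]12
F4 | step 2 | 11-epi enone lactone | O=C1OC[C@@]2(C)C=CC(=O)[C@@H](C)[C@H]12
F5 | step 2 | cross-conjugated lithium dienolate | O=C1OC[C@@]2(C)C=CC(O[Li])=C(C)[C@H]12
F6 | step 11 | lactol of 11 (anomers) | OC1OC[C@@]2(C)[C@@H](O[Si](CC)(CC)CC)C[C@H](O[Si](CC)(CC)CC)[C@H](C)[C@H]12
F7 | step 11 | C9 carbinol triol (C9 epimers) | CC(C)(C)[Si](c1ccccc1)(c1ccccc1)OCC/C(C)=C\[C@H](O)C1(SCCCS1)C(O)[C@H]1[C@@H](C)[C@@H](O[Si](CC)(CC)CC)C[C@H](O[Si](CC)(CC)CC)[C@]1(C)CO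
F8 | step 11 | C2 TBDPS ether of F7 | CC(C)(C)[Si](c1ccccc1)(c1ccccc1)OCC/C(C)=C\[C@H](O)C1(SCCCS1)C(O)[C@H]1[C@@H](C)[C@@H](O[Si](CC)(CC)CC)C[C@H](O[Si](CC)(CC)CC)[C@]1(C)CO[Si](c1ccccc1)(c1ccccc1)C(C)(C)C
F9 | step 11 | C2 TBDPS, C7 TES ether with free C9 hydroxyl | CC(C)(C)[Si](c1ccccc1)(c1ccccc1)OCC/C(C)=C\[C@H](O[Si](CC)(CC)CC)C1(SCCCS1)C(O)[C@H]1[C@@H](C)[C@@H](O[Si](CC)(CC)CC)C[C@H](O[Si](CC)(CC)CC)[C@]1(C)CO[Si](c1ccccc1)(c1ccccc1)C(C)(C)C
F10 | step 20 | macrocyclic 2-hydroxy-3-ketone | O=C1C/C(C)=C\[C@@H]2OC(=O)[C@](C)(O)[C@]2(O)[C@@H](OC(C)=O)[C@H]2[C@@H](C)[C@@H](OC(C)=O)C[C@H](OC(C)=O)[C@]2(C)[C@H]1O
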